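**Assumption:** cembrane numbering (C1–C20; C16 = lactone carbonyl, C17 = exo-methylene carbon) is used in the explanations, and (E)-3-methylpent-2-en-4-yn-1-ol, (R)-3-bromo-2-methylpropan-1-ol and allyl methoxymethyl ether are taken as purchasable.

## Retrosynthetic overview

1. Target 33 ⇐ Shi epoxidation of C3=C4 and O13-acetylation of triene γ-lactone 31, which arises by acyl migration from the bridged δ-lactone 29.
2. Key bond C1–C2: the 14-membered ring is closed by adding the C2 allylic radical to C1 of a 5-(methoxymethoxy)-5,6-dihydropyran-2-one; attack anti to O14 sets C1, and loss of acetate gives the exo-methylene.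
3. The δ-lactone ⇐ ring-closing metathesis of an acrylate made from the syn-alkoxyallylboration product of aldehyde 15 (sets C13 and C14).
4. Aldehyde 15 ⇐ Cu-catalysed sp3–sp3 coupling (C10–C11; C12 from the bromo alcohol) ⇐ Sharpless epoxidation/Red-Al (C8, E-C6=C7) ⇐ copper acetylide allylation (C5–C6).
5. Ring order: six-membered δ-lactone (metathesis) → 14-membered carbocycle (radical) → five-membered γ-lactone (translactonisation) → epoxide.

## Route

Step 1
Reactants: 1 3-methylbut-2-en-1-ol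
Product: 2 tert-butyldimethyl[(3-methylbut-2-en-1-yl)oxy]silane
Conditions: TBSCl, imidazole, DMF, 0 °C → rt
Reagents that add atoms: tert-butyldimethylsilyl chloride, CC(C)(C)[Si](C)(C)Cl
Why: Imidazole-promoted silylation protects the future C2 oxygen so that it survives the hydride and organometallic steps; no stereocentre is involved.

Step 2
Reactants: 2 tert-butyldimethyl[(3-methylbut-2-en-1-yl)oxy]silane
Product: 3 (E)-4-[(tert-butyldimethylsilyl)oxy]-2-methylbut-2-en-1-ol
Conditions: SeO2 (0.5 equiv), t-BuOOH, CH2Cl2, 0 °C → rt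
Reagents that add atoms: selenium dioxide, O=[Se]=O (reoxidised by tert-butyl hydroperoxide, CC(C)(C)OO)
Why: SeO2 allylic oxidation (ene reaction then [2,3]-sigmatropic shift) hydroxylates only the (E)-methyl group of the trisubstituted olefin, which fixes the (E)-geometry of the future C3=C4 bond.

Step 3
Reactants: 3 (E)-4-[(tert-butyldimethylsilyl)oxy]-2-methylbut-2-en-1-ol
Product: 4 tert-butyl{[(E)-4-bromo-3-methylbut-2-en-1-yl]oxy}dimethylsilane
Conditions: CBr4, PPh3, CH2Cl2, 0 °C
Reagents that add atoms: tetrabromomethane, BrC(Br)(Br)Br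
Why: Appel bromination converts the primary allylic alcohol into the bromide without allylic transposition or loss of olefin geometry.

Step 4
Reactants: 5 (E)-3-methylpent-2-en-4-yn-1-ol; 4 tert-butyl{[(E)-4-bromo-3-methylbut-2-en-1-yl]oxy}dimethylsilane
Product: 6 (2E,7E)-9-[(tert-butyldimethylsilyl)oxy]-3,7-dimethylnona-2,7-dien-4-yn-1-ol
Conditions: CuI (0.2 equiv), NaI (0.2 equiv), K2CO3, DMF, rt
Reagents that add atoms: none
Why: Copper acetylide allylation of the terminal alkyne at the unhindered CH2Br terminus forms C5–C6 and leaves both olefin geometries untouched.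

Step 5
Reactants: 6 (2E,7E)-9-[(tert-butyldimethylsilyl)oxy]-3,7-dimethylnona-2,7-dien-4-yn-1-ol
Product: 7 {(2R,3R)-3-[(E)-6-[(tert-butyldimethylsilyl)oxy]-4-methylhex-4-en-1-yn-1-yl]-3-methyloxiran-2-yl}methanol
Conditions: Ti(OiPr)4 (10 mol%), D-(−)-diethyl tartrate (12 mol%), t-BuOOH, 4 Å molecular sieves, CH2Cl2, −20 °C
Reagents that add atoms: tert-butyl hydroperoxide, CC(C)(C)OO
Why: Sharpless asymmetric epoxidation of the (E)-allylic alcohol with D-(−)-tartrate gives the (2R,3R)-epoxide and so fixes the tertiary C8–O stereocentre, while the isolated trisubstituted olefin has no directing hydroxyl and is not touched.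

Step 6
Reactants: 7 {(2R,3R)-3-[(E)-6-[(tert-butyldimethylsilyl)oxy]-4-methylhex-4-en-1-yn-1-yl]-3-methyloxiran-2-yl}methanol
Product: 9 (3S,4E,7E)-9-[(tert-butyldimethylsilyl)oxy]-3,7-dimethylnona-4,7-diene-1,3-diol, via alkynyl diol 8 (not isolated)
Conditions: NaAlH2(OCH2CH2OMe)2 (4 equiv), THF, 0 °C → 45 °C; aq. potassium sodium tartrate
Reagents that add atoms: none
Why: Red-Al reduction delivers hydride from the C10 alkoxyaluminate to C9 of the 2,3-epoxy alcohol (the C8–O bond and its configuration are retained), and the tertiary propargylic alkoxide so formed directs trans-hydroalumination of the alkyne to the (E)-C6=C7 olefin.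

Step 7
Reactants: 9 (3S,4E,7E)-9-[(tert-butyldimethylsilyl)oxy]-3,7-dimethylnona-4,7-diene-1,3-diol
Product: 10 (3S,4E,7E)-9-[(tert-butyldimethylsilyl)oxy]-1-iodo-3,7-dimethylnona-4,7-dien-3-ol
Conditions: I2, PPh3, imidazole, CH2Cl2, 0 °C
Reagents that add atoms: iodine, II
Why: Appel-type iodination is selective for the primary hydroxyl because the tertiary allylic alcohol is too hindered to form the alkoxyphosphonium ion.

Step 8
Reactants: 11 (R)-3-bromo-2-methylpropan-1-ol; 10 (3S,4E,7E)-9-[(tert-butyldimethylsilyl)oxy]-1-iodo-3,7-dimethylnona-4,7-dien-3-ol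
Product: 14 (2S,6S,7E,10E)-12-[(tert-butyldimethylsilyl)oxy]-2,6,10-trimethyldodeca-7,10-diene-1,6-diol, via chloromagnesium alkoxide 12 (not isolated), via alkoxide Grignard reagent 13 (not isolated)
Conditions: 11, i-PrMgCl (1 equiv), THF, −20 °C; Mg, 50 °C; then 10 (pretreated with i-PrMgCl, 1 equiv), Li2CuCl4 (5 mol%), THF, −30 → 0 °C
Reagents that add atoms: none
Why: Kochi-type Li2CuCl4-catalysed sp3–sp3 coupling of a Normant-type alkoxide Grignard reagent with the primary iodide forms C10–C11, and the C12 methyl stereocentre comes unchanged from 11.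

Step 9
Reactants: 14 (2S,6S,7E,10E)-12-[(tert-butyldimethylsilyl)oxy]-2,6,10-trimethyldodeca-7,10-diene-1,6-diol
Product: 15 (2S,6S,7E,10E)-12-[(tert-butyldimethylsilyl)oxy]-6-hydroxy-2,6,10-trimethyldodeca-7,10-dienal
Conditions: Dess–Martin periodinane, NaHCO3, CH2Cl2, 0 °C
Reagents that add atoms: none
Why: Buffered Dess–Martin oxidation gives the α-methyl aldehyde without epimerisation, and the tertiary alcohol cannot be oxidised.

Step 10
Reactants: 16 3-(methoxymethoxy)prop-1-ene; 15 (2S,6S,7E,10E)-12-[(tert-butyldimethylsilyl)oxy]-6-hydroxy-2,6,10-trimethyldodeca-7,10-dienal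
Product: 19 (3R,4R,5S,9S,10E,13E)-15-[(tert-butyldimethylsilyl)oxy]-3-(methoxymethoxy)-5,9,13-trimethylpentadeca-1,10,13-triene-4,9-diol, via lithiated allyl ether 17 (not isolated), via allylborane 18 (not isolated)
Conditions: 16, s-BuLi, THF, −78 °C; (−)-Ipc2BOMe; BF3·OEt2; then 15, −78 °C; NaOH, H2O2
Reagents that add atoms: none
Why: Brown syn-alkoxyallylboration, in which the (Z)-γ-alkoxyallylborane reacts through a chair transition state (13,14-syn) and the isopinocampheyl groups from (+)-α-pinene select the aldehyde face, gives 13R,14R under reagent control and hence the all-syn C12–C13–C14 triad.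

Step 11
Reactants: 20 2-(bromomethyl)prop-2-enoic acid
Product: 21 2-(acetoxymethyl)prop-2-enoic acid
Conditions: KOAc, AcOH, 60 °C
Reagents that add atoms: potassium acetate, CC(=O)[O-].[K+]
Why: Displacement of the allylic bromide by acetate (SN2/SN2′, same product) gives the acrylic acid that carries the future C17 leaving group.

Step 12
Reactants: 21 2-(acetoxymethyl)prop-2-enoic acid; 19 (3R,4R,5S,9S,10E,13E)-15-[(tert-butyldimethylsilyl)oxy]-3-(methoxymethoxy)-5,9,13-trimethylpentadeca-1,10,13-triene-4,9-diol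
Product: 23 (3R,4R,5S,9S,10E,13E)-15-[(tert-butyldimethylsilyl)oxy]-9-hydroxy-3-(methoxymethoxy)-5,9,13-trimethylpentadeca-1,10,13-trien-4-yl 2-(acetoxymethyl)prop-2-enoate, via acid chloride 22 (not isolated)
Conditions: 21, (COCl)2, DMF (cat.), CH2Cl2, 0 °C; then 19, i-Pr2NEt, CH2Cl2, 0 °C → rt
Reagents that add atoms: none
Why: Acylation of the secondary C13 hydroxyl by the acid chloride without a nucleophilic catalyst (the tertiary C8 hydroxyl does not react) places the acrylate next to the C14 vinyl group.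

Step 13
Reactants: 23 (3R,4R,5S,9S,10E,13E)-15-[(tert-butyldimethylsilyl)oxy]-9-hydroxy-3-(methoxymethoxy)-5,9,13-trimethylpentadeca-1,10,13-trien-4-yl 2-(acetoxymethyl)prop-2-enoate
Product: 24 {(5R,6R)-6-[(2S,6S,7E,10E)-12-[(tert-butyldimethylsilyl)oxy]-6-hydroxy-6,10-dimethyldodeca-7,10-dien-2-yl]-5-(methoxymethoxy)-2-oxo-5,6-dihydro-2H-pyran-3-yl}methyl acetate
Conditions: second-generation Grubbs catalyst (10 mol%), toluene (5 mM), 80 °C
Reagents that add atoms: none
Why: Ring-closing metathesis of the acrylate with the adjacent vinyl group gives the six-membered α,β-unsaturated δ-lactone (C1=C15), the fastest ring closure open to the ruthenium carbene, and no stereocentre is touched.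

Step 14
Reactants: 24 {(5R,6R)-6-[(2S,6S,7E,10E)-12-[(tert-butyldimethylsilyl)oxy]-6-hydroxy-6,10-dimethyldodeca-7,10-dien-2-yl]-5-(methoxymethoxy)-2-oxo-5,6-dihydro-2H-pyran-3-yl}methyl acetate
Product: 25 {(5R,6R)-6-[(2S,6S,7E,10E)-6,12-dihydroxy-6,10-dimethyldodeca-7,10-dien-2-yl]-5-(methoxymethoxy)-2-oxo-5,6-dihydro-2H-pyran-3-yl}methyl acetate
Conditions: HF·pyridine, pyridine, THF, 0 °C → rt
Reagents that add atoms: none
Why: Fluoride desilylation frees the primary allylic alcohol, while the acetal, the acetate and the lactone are inert to buffered HF·pyridine.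

Step 15
Reactants: 25 {(5R,6R)-6-[(2S,6S,7E,10E)-6,12-dihydroxy-6,10-dimethyldodeca-7,10-dien-2-yl]-5-(methoxymethoxy)-2-oxo-5,6-dihydro-2H-pyran-3-yl}methyl acetate
Product: 27 {(5R,6R)-6-[(2S,6S,7E,10E)-12-bromo-6-hydroxy-6,10-dimethyldodeca-7,10-dien-2-yl]-5-(methoxymethoxy)-2-oxo-5,6-dihydro-2H-pyran-3-yl}methyl acetate, via allylic mesylate 26 (not isolated)
Conditions: MsCl, Et3N, CH2Cl2, −40 °C; then LiBr, THF, 0 °C
Reagents that add atoms: lithium bromide, [Li+].[Br-]
Why: Mesylation of the primary allylic hydroxyl and SN2 displacement by bromide give the radical precursor without touching the tertiary alcohol or the olefin geometry.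

Step 16
Reactants: 27 {(5R,6R)-6-[(2S,6S,7E,10E)-12-bromo-6-hydroxy-6,10-dimethyldodeca-7,10-dien-2-yl]-5-(methoxymethoxy)-2-oxo-5,6-dihydro-2H-pyran-3-yl}methyl acetate
Product: 29 (1S,3E,6E,8S,12S,13R,14R)-8-hydroxy-14-(methoxymethoxy)cembra-3,6,15(17)-trien-16,13-olide, via acetoxymethyl lactone 28 (not isolated)
Conditions: Bu3SnH (1.3 equiv) and AIBN (0.2 equiv) added over 12 h, benzene (1 mM), 80 °C; then DBU (2 equiv), rt
Reagents that add atoms: none
Why: Proposed new method: the tin radical abstracts the allylic bromine, the (E)-allyl radical adds through its primary terminus C2 to the β-carbon C1 of the unsaturated δ-lactone (14-membered Giese-type macrocyclisation) anti to the pseudoaxial OMOM group on C14 so that C1 becomes S, the α-lactone radical is reduced by Bu3SnH and DBU then expels acetate (E1cB) to give the exo-methylene; the closest known reaction types are allylic-radical macrocyclisation onto enones and anti-selective radical conjugate addition to γ-oxygenated unsaturated lactones.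

Step 17
Reactants: 29 (1S,3E,6E,8S,12S,13R,14R)-8-hydroxy-14-(methoxymethoxy)cembra-3,6,15(17)-trien-16,13-olide
Product: 31 (1S,3E,6E,8S,12S,13R,14R)-8,13-dihydroxycembra-3,6,15(17)-trien-16,14-olide, via hydroxy delta-lactone 30 (not isolated)
Conditions: TMSOTf, 2,2′-bipyridyl, CH2Cl2, 0 °C; H2O; then DBU (0.1 equiv), CH2Cl2, rt
Reagents that add atoms: none
Why: TMSOTf/2,2′-bipyridyl cleaves the MOM acetal under non-protic conditions and base-catalysed 1,2-acyl migration (translactonisation) then moves the acyl group from O13 to O14, the fused γ-lactone being favoured over the bridged δ-lactone, with no stereocentre touched (C2 trans to O14 in 29 becomes the cis ring fusion).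

Step 18
Reactants: 31 (1S,3E,6E,8S,12S,13R,14R)-8,13-dihydroxycembra-3,6,15(17)-trien-16,14-olide
Product: 32 (1S,3E,6E,8S,12S,13R,14R)-13-acetoxy-8-hydroxycembra-3,6,15(17)-trien-16,14-olide
Conditions: Ac2O, pyridine, DMAP (cat.), CH2Cl2, 0 °C
Reagents that add atoms: acetic anhydride, CC(=O)OC(C)=O
Why: Acetylation takes the only secondary hydroxyl (C13), since the tertiary C8 hydroxyl is not acylated at 0 °C.

Step 19
Reactants: 32 (1S,3E,6E,8S,12S,13R,14R)-13-acetoxy-8-hydroxycembra-3,6,15(17)-trien-16,14-olide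
Product: 33 (1S,3R,4R,6E,8S,12S,13R,14R)-13-acetoxy-3,4-epoxy-8-hydroxycembra-6,15(17)-dien-16,14-olide
Conditions: D-fructose-derived Shi ketone (30 mol%), Oxone (2KHSO5·KHSO4·K2SO4), K2CO3, Bu4NHSO4, MeCN/CH2(OMe)2/aq. Na2B4O7 buffer (pH 10.5), 0 °C
Reagents that add atoms: potassium peroxymonosulfate, [K+].[O-]S(=O)(=O)OO
Why: Shi asymmetric epoxidation, in which the dioxirane of the D-fructose-derived ketone transfers oxygen through a spiro transition state to the electron-rich (E)-trisubstituted C3=C4 olefin, gives the (3R,4R)-epoxide under reagent control, while the C6=C7 olefin (deactivated by the allylic hydroxyl and flanked by the quaternary C8) and the electron-poor exo-methylene react more slowly.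

## Compound list

1 | 3-methylbut-2-en-1-ol | CC(C)=CCO | starting material
2 | tert-butyldimethyl[(3-methylbut-2-en-1-yl)oxy]silane | CC(C)=CCO[Si](C)(C)C(C)(C)C | intermediate
3 | (E)-4-[(tert-butyldimethylsilyl)oxy]-2-methylbut-2-en-1-ol | OC/C(C)=C/CO[Si](C)(C)C(C)(C)C | intermediate
4 | tert-butyl{[(E)-4-bromo-3-methylbut-2-en-1-yl]oxy}dimethylsilane | BrC/C(C)=C/CO[Si](C)(C)C(C)(C)C | intermediate
5 | (E)-3-methylpent-2-en-4-yn-1-ol | OC/C=C(\C)C#C | starting material
6 | (2E,7E)-9-[(tert-butyldimethylsilyl)oxy]-3,7-dimethylnona-2,7-dien-4-yn-1-ol | OC/C=C(\C)C#CC/C(C)=C/CO[Si](C)(C)C(C)(C)C | intermediate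
7 | {(2R,3R)-3-[(E)-6-[(tert-butyldimethylsilyl)oxy]-4-methylhex-4-en-1-yn-1-yl]-3-methyloxiran-2-yl}methanol | OC[C@H]1O[C@]1(C)C#CC/C(C)=C/CO[Si](C)(C)C(C)(C)C | intermediate
8 | (3S,7E)-9-[(tert-butyldimethylsilyl)oxy]-3,7-dimethylnon-7-en-4-yne-1,3-diol (as its aluminate) | OCC[C@](C)(O)C#CC/C(C)=C/CO[Si](C)(C)C(C)(C)C | intermediate
9 | (3S,4E,7E)-9-[(tert-butyldimethylsilyl)oxy]-3,7-dimethylnona-4,7-diene-1,3-diol | OCC[C@](C)(O)/C=C/C/C(C)=C/CO[Si](C)(C)C(C)(C)C | intermediate
10 | (3S,4E,7E)-9-[(tert-butyldimethylsilyl)oxy]-1-iodo-3,7-dimethylnona-4,7-dien-3-ol | ICC[C@](C)(O)/C=C/C/C(C)=C/CO[Si](C)(C)C(C)(C)C | intermediate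
11 | (R)-3-bromo-2-methylpropan-1-ol | OC[C@@H](C)CBr | starting material
12 | chloromagnesium (R)-3-bromo-2-methylpropan-1-olate | Cl[Mg]OC[C@@H](C)CBr | intermediate
13 | bromo[(R)-3-(chloromagnesiooxy)-2-methylpropyl]magnesium | Cl[Mg]OC[C@@H](C)C[Mg]Br | intermediate
14 | (2S,6S,7E,10E)-12-[(tert-butyldimethylsilyl)oxy]-2,6,10-trimethyldodeca-7,10-diene-1,6-diol | OC[C@@H](C)CCC[C@](C)(O)/C=C/C/C(C)=C/CO[Si](C)(C)C(C)(C)C | intermediate
15 | (2S,6S,7E,10E)-12-[(tert-butyldimethylsilyl)oxy]-6-hydroxy-2,6,10-trimethyldodeca-7,10-dienal | O=C[C@@H](C)CCC[C@](C)(O)/C=C/C/C(C)=C/CO[Si](C)(C)C(C)(C)C | intermediate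
16 | 3-(methoxymethoxy)prop-1-ene | C=CCOCOC | starting material
17 | (Z)-3-(methoxymethoxy)allyllithium | [Li]C/C=C\OCOC | intermediate
18 | [(Z)-3-(methoxymethoxy)allyl]diisopinocampheylborane (isopinocampheyl groups from (+)-α-pinene) | COCO/C=C\CB([C@@H]1C[C@@H]2C[C@H]([C@H]1C)C2(C)C)[C@@H]1C[C@@H]2C[C@H]([C@H]1C)C2(C)C | intermediate
19 | (3R,4R,5S,9S,10E,13E)-15-[(tert-butyldimethylsilyl)oxy]-3-(methoxymethoxy)-5,9,13-trimethylpentadeca-1,10,13-triene-4,9-diol | C=C[C@@H](OCOC)[C@H](O)[C@@H](C)CCC[C@](C)(O)/C=C/C/C(C)=C/CO[Si](C)(C)C(C)(C)C | intermediate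
20 | 2-(bromomethyl)prop-2-enoic acid | OC(=O)C(=C)CBr | starting material
21 | 2-(acetoxymethyl)prop-2-enoic acid | CC(=O)OCC(=C)C(=O)O | intermediate
22 | 2-(acetoxymethyl)prop-2-enoyl chloride | CC(=O)OCC(=C)C(Cl)=O | intermediate
23 | (3R,4R,5S,9S,10E,13E)-15-[(tert-butyldimethylsilyl)oxy]-9-hydroxy-3-(methoxymethoxy)-5,9,13-trimethylpentadeca-1,10,13-trien-4-yl 2-(acetoxymethyl)prop-2-enoate | C=C[C@@H](OCOC)[C@H](OC(=O)C(=C)COC(C)=O)[C@@H](C)CCC[C@](C)(O)/C=C/C/C(C)=C/CO[Si](C)(C)C(C)(C)C | intermediate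
24 | {(5R,6R)-6-[(2S,6S,7E,10E)-12-[(tert-butyldimethylsilyl)oxy]-6-hydroxy-6,10-dimethyldodeca-7,10-dien-2-yl]-5-(methoxymethoxy)-2-oxo-5,6-dihydro-2H-pyran-3-yl}methyl acetate | CC(=O)OCC1=C[C@@H](OCOC)[C@@H]([C@@H](C)CCC[C@](C)(O)/C=C/C/C(C)=C/CO[Si](C)(C)C(C)(C)C)OC1=O | intermediate
25 | {(5R,6R)-6-[(2S,6S,7E,10E)-6,12-dihydroxy-6,10-dimethyldodeca-7,10-dien-2-yl]-5-(methoxymethoxy)-2-oxo-5,6-dihydro-2H-pyran-3-yl}methyl acetate | CC(=O)OCC1=C[C@@H](OCOC)[C@@H]([C@@H](C)CCC[C@](C)(O)/C=C/C/C(C)=C/CO)OC1=O | intermediate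
26 | 12-O-methanesulfonate of 25 (primary allylic mesylate) | CC(=O)OCC1=C[C@@H](OCOC)[C@@H]([C@@H](C)CCC[C@](C)(O)/C=C/C/C(C)=C/COS(C)(=O)=O)OC1=O | intermediate
27 | {(5R,6R)-6-[(2S,6S,7E,10E)-12-bromo-6-hydroxy-6,10-dimethyldodeca-7,10-dien-2-yl]-5-(methoxymethoxy)-2-oxo-5,6-dihydro-2H-pyran-3-yl}methyl acetate | CC(=O)OCC1=C[C@@H](OCOC)[C@@H]([C@@H](C)CCC[C@](C)(O)/C=C/C/C(C)=C/CBr)OC1=O | intermediate
28 | (1S,3E,6E,8S,12S,13R,14R)-17-acetoxy-8-hydroxy-14-(methoxymethoxy)cembra-3,6-dien-16,13-olide (both C15 epimers) | CC(=O)OCC1C(=O)O[C@H]2[C@H](OCOC)[C@H]1C/C=C(\C)C/C=C/[C@@](C)(O)CCC[C@@H]2C | intermediate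
29 | (1S,3E,6E,8S,12S,13R,14R)-8-hydroxy-14-(methoxymethoxy)cembra-3,6,15(17)-trien-16,13-olide | C=C1C(=O)O[C@H]2[C@H](OCOC)[C@H]1C/C=C(\C)C/C=C/[C@@](C)(O)CCC[C@@H]2C | intermediate
30 | (1S,3E,6E,8S,12S,13R,14R)-8,14-dihydroxycembra-3,6,15(17)-trien-16,13-olide | C=C1C(=O)O[C@H]2[C@H](O)[C@H]1C/C=C(\C)C/C=C/[C@@](C)(O)CCC[C@@H]2C | intermediate
31 | (1S,3E,6E,8S,12S,13R,14R)-8,13-dihydroxycembra-3,6,15(17)-trien-16,14-olide | C=C1C(=O)O[C@H]2[C@H](O)[C@@H](C)CCC[C@](C)(O)/C=C/C/C(C)=C/C[C@@H]12 | intermediate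
32 | (1S,3E,6E,8S,12S,13R,14R)-13-acetoxy-8-hydroxycembra-3,6,15(17)-trien-16,14-olide | C=C1C(=O)O[C@H]2[C@H](OC(C)=O)[C@@H](C)CCC[C@](C)(O)/C=C/C/C(C)=C/C[C@@H]12 | intermediate
33 | (1S,3R,4R,6E,8S,12S,13R,14R)-13-acetoxy-3,4-epoxy-8-hydroxycembra-6,15(17)-dien-16,14-olide (CNP0202356.4) | C=C1C(=O)O[C@H]2[C@H](OC(C)=O)[C@@H](C)CCC[C@](C)(O)/C=C/C[C@@]3(C)O[C@@H]3C[C@@H]12 | target

## Step count and weak points

Total steps: 19. Longest linear sequence: 18 (from 1 through steps 1–10 and 12–19 to 33).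

The most fragile operation is step 16. A stabilised allylic radical adds slowly to a β-substituted lactone and may be reduced by the stannane before the ring closes. The fallback sets out from 27 and replaces the reductive chain by a degenerative xanthate transfer that contains no hydrogen donor. KSC(S)OEt in acetone at 0 °C converts 27 into the S-allyl O-ethyl dithiocarbonate F1. Dilauroyl peroxide, added in portions to a refluxing 1 mM solution in 1,2-dichloroethane, then drives the same 14-membered ring closure, and the adduct radical is stored as the tertiary xanthate F2. Bu3SnH/AIBN removes the xanthate group, and the sequence comes back to the route at 28 (DBU then gives 29).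

The second weak point is step 17, where the acyl group may fail to move from O13 to O14 or the exo-methylene may isomerise under base. The fallback sets out from 29: after the same TMSOTf/2,2′-bipyridyl cleavage, aqueous LiOH in THF at 0 °C opens the lactone to the trihydroxy acid F3. EDC·HCl/HOBt in CH2Cl2 (2 mM) recloses it, the five-membered ring onto O14 forming faster than the six-membered one, and the route is rejoined at 31.

The third is step 19, where the C6=C7 olefin may compete or the macrocycle may override the catalyst's facial preference. The fallback sets out from 32: NBS in THF/H2O at 0 °C attacks only the electron-rich trisubstituted olefin and gives the anti bromohydrin F4 (Br on C3, OH on C4). Cs2CO3 in MeCN closes the epoxide with inversion at C3, which returns to the route at 33. Because the oxygen ends on the face opposite to the one first attacked by the electrophile, this sequence gives the diastereomer complementary to direct substrate-controlled oxygen transfer.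

Further compounds
F1 | step 16 | {(5R,6R)-6-[(2S,6S,7E,10E)-12-[(ethoxycarbonothioyl)sulfanyl]-6-hydroxy-6,10-dimethyldodeca-7,10-dien-2-yl]-5-(methoxymethoxy)-2-oxo-5,6-dihydro-2H-pyran-3-yl}methyl acetate | CC(=O)OCC1=C[C@@H](OCOC)[C@@H]([C@@H](C)CCC[C@](C)(O)/C=C/C/C(C)=C/CSC(=S)OCC)OC1=O
F2 | step 16 | compound 28 carrying an (ethoxycarbonothioyl)sulfanyl group in place of hydrogen on C15 (other stereocentres as in 28; both C15 epimers) | CCOC(=S)SC1(COC(C)=O)C(=O)O[C@H]2[C@H](OCOC)[C@H]1C/C=C(\C)C/C=C/[C@@](C)(O)CCC[C@@H]2C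
F3 | step 17 | (1S,3E,6E,8S,12S,13R,14R)-8,13,14-trihydroxycembra-3,6,15(17)-trien-16-oic acid | C=C(C(=O)O)[C@@H]1C/C=C(\C)C/C=C/[C@@](C)(O)CCC[C@H](C)[C@@H](O)[C@@H]1O
F4 | step 19 | (1S,3S,4R,6E,8S,12S,13R,14R)-13-acetoxy-3-bromo-4,8-dihydroxycembra-6,15(17)-dien-16,14-olide | C=C1C(=O)O[C@H]2[C@H](OC(C)=O)[C@@H](C)CCC[C@](C)(O)/C=C/C[C@@](C)(O)[C@@H](Br)C[C@@H]12
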